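**Retrosynthetic overview**

1. The strategy rests on lower ring C: O1–C2 and C3–OH are 2,3-cis (2R,3R), which is anti addition of O1 and O3 across a Z C2=C3 bond, so ring C is opened at O1–C2 to a (2R,3S)-cis-oxirane attacked at benzylic C2 by the C8a hydroxyl.
2. That C8a hydroxyl is the only free phenol and sits between the upper-unit C4 substituent and the chain (the other flanking oxygen, O5, is a benzyl ether), so only the 4→8 isomer can form.
3. The oxirane comes from the Z alkene ((S,S)-(salen)MnCl), the alkene from the alkyne (Pd/CaCO3 poisoned with Pb(OAc)2); the upper C4–lower C8 bond is cut to the benzylated leucorobinetinidin C4 cation (from (+)-dihydrorobinetin) and an ortho-propargylated 3,5-dibenzyloxyphenol.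
4. The lower C4–C4a bond comes from a Nicholas reaction of 3,5-dibenzyloxyphenol (lower ring A) with the Co2(CO)6 complex of an aryl propynol made from 3,4,5-trihydroxybenzaldehyde (lower ring B).
5. Ring order: upper rings A, C and B are bought in dihydrorobinetin; lower ring C is the only ring closed, in the key step; nine benzyl ethers are removed last.

Key step: step 13

Assumption: 3,5-dibenzyloxyphenol and 3,4,5-trihydroxybenzaldehyde are bought as such, so both lower ring A oxygens (O5, O7) are benzyl ethers and the key-step product is the nona-O-benzyl ether.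

**Route**

Step 1
Reactants: 1 (+)-dihydrorobinetin, (2R,3R)-3,7-dihydroxy-2-(3,4,5-trihydroxyphenyl)chroman-4-one
Product: 2 (2R,3R)-7-benzyloxy-3-hydroxy-2-(3,4,5-tribenzyloxyphenyl)chroman-4-one
Conditions: BnBr (4.4 equiv), K2CO3, DMF, N2, rt
Reagents that add atoms: benzyl bromide, BrCc1ccccc1
Why: Williamson ether synthesis in which K2CO3 ionises only the four phenols, so the secondary 3-hydroxyl stays free and the thermodynamically preferred 2,3-trans ketol keeps C2 and C3.

Step 2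
Reactants: 2 (2R,3R)-7-benzyloxy-3-hydroxy-2-(3,4,5-tribenzyloxyphenyl)chroman-4-one
Product: 3 (2R,3S,4R)-7-benzyloxy-2-(3,4,5-tribenzyloxyphenyl)chromane-3,4-diol
Conditions: NaBH4, THF–MeOH, 0 °C
Reagents that add atoms: none
Why: Borohydride reduction of the aryl ketone, hydride adding syn to the 3-hydroxyl to give the all-equatorial 3,4-trans diol (4R); this centre is erased when C4 is ionised in step 8.

Step 3
Reactants: 4 3,4,5-trihydroxybenzaldehyde
Product: 5 3,4,5-tribenzyloxybenzaldehyde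
Conditions: BnBr (3.5 equiv), K2CO3, DMF, 60 °C
Reagents that add atoms: benzyl bromide, BrCc1ccccc1
Why: Williamson ether synthesis on three phenoxides, the aldehyde being inert to carbonate.

Step 4
Reactants: 5 3,4,5-tribenzyloxybenzaldehyde
Product: 6 1,2,3-tribenzyloxy-5-(2,2-dibromovinyl)benzene
Conditions: CBr4, PPh3, CH2Cl2, 0 °C
Reagents that add atoms: carbon tetrabromide, BrC(Br)(Br)Br
Why: First stage of the Corey–Fuchs reaction, a Wittig-type olefination of the aldehyde by the dibromomethylene ylide formed from PPh3 and CBr4.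

Step 5
Reactants: 6 1,2,3-tribenzyloxy-5-(2,2-dibromovinyl)benzene
Product: 8 3-(3,4,5-tribenzyloxyphenyl)prop-2-yn-1-ol, via lithium (3,4,5-tribenzyloxyphenyl)acetylide 7 (not isolated)
Conditions: n-BuLi (2.2 equiv), THF, −78 °C; then (CH2O)n, −78 °C to rt; H2O
Reagents that add atoms: paraformaldehyde (as formaldehyde), C=O
Why: Second stage of the Corey–Fuchs reaction (bromine–lithium exchange and Fritsch–Buttenberg–Wiechell rearrangement to the lithium acetylide), which is then hydroxymethylated by formaldehyde.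

Step 6
Reactants: 8 3-(3,4,5-tribenzyloxyphenyl)prop-2-yn-1-ol
Product: 9 hexacarbonyldicobalt complex of alkynol 8 (μ-alkyne)Co2(CO)6
Conditions: Co2(CO)8, CH2Cl2, rt
Reagents that add atoms: dicobalt octacarbonyl, O=C=[Co](=C=O)(=C=O)(=C=O)[Co](=C=O)(=C=O)(=C=O)=C=O
Why: Alkyne complexation by Co2(CO)8 with loss of two carbonyl ligands, which sets up the propargylic position for Nicholas ionisation.

Step 7
Reactants: 9 hexacarbonyldicobalt complex of alkynol 8; 10 3,5-dibenzyloxyphenol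
Product: 12 3,5-dibenzyloxy-2-[3-(3,4,5-tribenzyloxyphenyl)prop-2-yn-1-yl]phenol, via Co2(CO)6 complex of the propargylated phenol 11 (not isolated)
Conditions: 10 (3 equiv), BF3·OEt2, CH2Cl2, −40 to −10 °C; then Me3NO, THF, rt
Reagents that add atoms: none
Why: Nicholas reaction in which BF3 ionises the propargylic alcohol to the Co2(CO)6-stabilised cation, which alkylates the phenol at a carbon ortho to the hydroxyl (the other free carbon lies between two benzyloxy groups; excess phenol limits double alkylation), after which amine-oxide oxidation of the carbonyl ligands frees the alkyne.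

Step 8
Reactants: 3 (2R,3S,4R)-7-benzyloxy-2-(3,4,5-tribenzyloxyphenyl)chromane-3,4-diol; 12 3,5-dibenzyloxy-2-[3-(3,4,5-tribenzyloxyphenyl)prop-2-yn-1-yl]phenol
Product: 13 (2R,3S,4S)-7-benzyloxy-4-{4,6-dibenzyloxy-2-hydroxy-3-[3-(3,4,5-tribenzyloxyphenyl)prop-2-yn-1-yl]phenyl}-2-(3,4,5-tribenzyloxyphenyl)chroman-3-ol
Conditions: 12 (1.5 equiv), BF3·OEt2 (promoter), CH2Cl2, −30 to 0 °C
Reagents that add atoms: none
Why: Lewis-acid ionisation of the benzylic 4-hydroxyl gives the C4 cation stabilised by the para 7-benzyloxy group, which is captured in a Friedel–Crafts alkylation (the flavan-3,4-diol/phenol condensation of proanthocyanidin chemistry) by the ring carbon of 12 ortho to its hydroxyl, attack anti to the neighbouring 3-hydroxyl setting C4 as S (3,4-trans).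

Step 9
Reactants: 13 the C4-arylated alkyne of step 8
Product: 14 (2R,3S,4S)-7-benzyloxy-4-{4,6-dibenzyloxy-2-hydroxy-3-[(2Z)-3-(3,4,5-tribenzyloxyphenyl)prop-2-en-1-yl]phenyl}-2-(3,4,5-tribenzyloxyphenyl)chroman-3-ol
Conditions: H2 (1 atm), Pd/CaCO3 poisoned with Pb(OAc)2, quinoline, EtOAc, rt
Reagents that add atoms: none
Why: Lindlar semihydrogenation, syn delivery of hydrogen on the poisoned surface giving the Z alkene while leaving the benzyl ethers alone.

Step 10
Reactants: 14 the Z alkene of step 9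
Product: 15 bis(triethylsilyl) ether of 14 (silyl groups on the chroman 3-oxygen and on the phenol oxygen)
Conditions: Et3SiOTf, 2,6-lutidine, CH2Cl2, −20 °C
Reagents that add atoms: triethylsilyl trifluoromethanesulfonate, CC[Si](CC)(CC)OS(=O)(=O)C(F)(F)F
Why: Silylation with a silyl triflate, reactive enough for the two hindered hydroxyls, masks the oxidisable phenol (and the 3-hydroxyl) for the epoxidation with groups that fluoride can later remove without base.

Step 11
Reactants: 15 bis(triethylsilyl) ether of the Z alkene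
Product: 16 bis(triethylsilyl) ether of (2R,3S,4S)-7-benzyloxy-4-{4,6-dibenzyloxy-2-hydroxy-3-{[(2R,3S)-3-(3,4,5-tribenzyloxyphenyl)oxiran-2-yl]methyl}phenyl}-2-(3,4,5-tribenzyloxyphenyl)chroman-3-ol
Conditions: (S,S)-(salen)MnCl (5 mol%; trivalent manganese, salen = N,N'-bis(3,5-di-tert-butylsalicylidene)cyclohexane-1,2-diaminate), mCPBA, NMO, CH2Cl2, −78 °C
Reagents that add atoms: 3-chloroperoxybenzoic acid, OOC(=O)c1cccc(Cl)c1
Why: Jacobsen–Katsuki epoxidation of a Z aryl alkene, the best substrate class for this catalyst, in which side-on approach to the oxo-manganese species of the (S,S)-catalyst should deliver oxygen to the face giving the (2R,3S)-cis-oxirane (benzylic carbon S), by analogy with cis-β-methylstyrene and indene, which give the (1S,2R)-oxides with the same catalyst, while NMO at −78 °C suppresses the uncatalysed peracid pathway.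

Step 12
Reactants: 16 bis(triethylsilyl) ether of the cis-epoxide
Product: 17 (2R,3S,4S)-7-benzyloxy-4-{4,6-dibenzyloxy-2-hydroxy-3-{[(2R,3S)-3-(3,4,5-tribenzyloxyphenyl)oxiran-2-yl]methyl}phenyl}-2-(3,4,5-tribenzyloxyphenyl)chroman-3-ol
Conditions: Bu4NF/AcOH (1:1), THF, 0 °C to rt; used crude
Reagents that add atoms: none
Why: Fluoride-induced desilylation of both silyl ethers, buffered with acetic acid so that the liberated phenol stays protonated, since a phenoxide would open the oxirane at C3 in the 5-exo mode.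

Step 13
Reactants: 17 the free phenol cis-epoxide of step 12
Product: 18 nona-O-benzyl robinetinidol-(4α→8)-epigallocatechin, (2R,3R)-5,7-dibenzyloxy-8-[(2R,3S,4S)-7-benzyloxy-3-hydroxy-2-(3,4,5-tribenzyloxyphenyl)chroman-4-yl]-2-(3,4,5-tribenzyloxyphenyl)chroman-3-ol
Conditions: CSA (10 mol%), CH2Cl2, −40 to −20 °C
Reagents that add atoms: none
Why: Protonation of the oxirane oxygen polarises the benzylic C2–O bond and the C8a hydroxyl attacks C2 from the rear while the oxirane oxygen stays on C3 as the 3-hydroxyl, which is the acid-catalysed intramolecular opening of an aryl epoxide by an ortho-phenol used for flavan-3-ols. Ring C closes in the 6-endo-tet mode, preferred over 5-exo attack at C3 because only C2 carries the cation-stabilising aryl group. C2 becomes R by inversion of the S-configured benzylic oxirane carbon, so it is controlled by the epoxide configuration set in step 11, and C3 (R) is carried over unchanged; anti addition across the former Z alkene is what makes the unit 2,3-cis. The step needs inversion instead of a free-cation pathway, which a weak catalytic acid, a non-polar solvent and low temperature should secure, and it needs 4→8 regiochemistry, which is secured because the C8a hydroxyl is the only free phenol and the other oxygen flanking the chain (O5) is a benzyl ether. The upper C4–C8 bond belongs to a 5-deoxy unit and should not be cleaved by this acid.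

Step 14
Reactants: 18 nona-O-benzyl robinetinidol-(4α→8)-epigallocatechin
Product: 19 robinetinidol-(4α→8)-epigallocatechin (CNP0275321.3), (2R,3R)-8-[(2R,3S,4S)-3,7-dihydroxy-2-(3,4,5-trihydroxyphenyl)chroman-4-yl]-2-(3,4,5-trihydroxyphenyl)chromane-3,5,7-triol
Conditions: H2 (1 atm), Pd(OH)2/C, THF–MeOH, rt; work-up under argon
Reagents that add atoms: none
Why: Catalytic hydrogenolysis of the nine benzyl aryl ethers, conditions under which the flavan C2–O1 bonds and the C4–C8 bond are normally retained and no stereocentre is touched.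

**Compound list**

1 | (+)-dihydrorobinetin, (2R,3R)-3,7-dihydroxy-2-(3,4,5-trihydroxyphenyl)chroman-4-one | Oc1ccc2c(c1)O[C@H](c1cc(O)c(O)c(O)c1)[C@@H](O)C2=O | starting material
2 | (2R,3R)-7-benzyloxy-3-hydroxy-2-(3,4,5-tribenzyloxyphenyl)chroman-4-one | c5ccccc5COc1ccc2c(c1)O[C@H](c3cc(OCc5ccccc5)c(OCc5ccccc5)c(OCc5ccccc5)c3)[C@@H](O)C2=O | intermediate
3 | (2R,3S,4R)-7-benzyloxy-2-(3,4,5-tribenzyloxyphenyl)chromane-3,4-diol | c5ccccc5COc1ccc2c(c1)O[C@H](c3cc(OCc5ccccc5)c(OCc5ccccc5)c(OCc5ccccc5)c3)[C@@H](O)[C@@H]2O | intermediate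
4 | 3,4,5-trihydroxybenzaldehyde | O=Cc1cc(O)c(O)c(O)c1 | starting material
5 | 3,4,5-tribenzyloxybenzaldehyde | O=Cc1cc(OCc2ccccc2)c(OCc2ccccc2)c(OCc2ccccc2)c1 | intermediate
6 | 1,2,3-tribenzyloxy-5-(2,2-dibromovinyl)benzene | BrC(Br)=Cc1cc(OCc2ccccc2)c(OCc2ccccc2)c(OCc2ccccc2)c1 | intermediate
7 | lithium (3,4,5-tribenzyloxyphenyl)acetylide | [Li]C#Cc1cc(OCc2ccccc2)c(OCc2ccccc2)c(OCc2ccccc2)c1 | intermediate
8 | 3-(3,4,5-tribenzyloxyphenyl)prop-2-yn-1-ol | OCC#Cc1cc(OCc2ccccc2)c(OCc2ccccc2)c(OCc2ccccc2)c1 | intermediate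
9 | hexacarbonyldicobalt complex of alkynol 8, the alkyne bridging the Co–Co bond | OCC12[Co]3(=C=O)(=C=O)(=C=O)[Co]1(=C=O)(=C=O)(=C=O)C23c4cc(OCc5ccccc5)c(OCc5ccccc5)c(OCc5ccccc5)c4 | intermediate
10 | 3,5-dibenzyloxyphenol | Oc1cc(OCc2ccccc2)cc(OCc2ccccc2)c1 | starting material
11 | hexacarbonyldicobalt complex of alkyne 12 | Oc6cc(OCc5ccccc5)cc(OCc5ccccc5)c6CC12[Co]3(=C=O)(=C=O)(=C=O)[Co]1(=C=O)(=C=O)(=C=O)C23c4cc(OCc5ccccc5)c(OCc5ccccc5)c(OCc5ccccc5)c4 | intermediate
12 | 3,5-dibenzyloxy-2-[3-(3,4,5-tribenzyloxyphenyl)prop-2-yn-1-yl]phenol | Oc1cc(OCc2ccccc2)cc(OCc2ccccc2)c1CC#Cc1cc(OCc2ccccc2)c(OCc2ccccc2)c(OCc2ccccc2)c1 | intermediate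
13 | (2R,3S,4S)-7-benzyloxy-4-{4,6-dibenzyloxy-2-hydroxy-3-[3-(3,4,5-tribenzyloxyphenyl)prop-2-yn-1-yl]phenyl}-2-(3,4,5-tribenzyloxyphenyl)chroman-3-ol | c5ccccc5COc1ccc2c(c1)O[C@H](c3cc(OCc5ccccc5)c(OCc5ccccc5)c(OCc5ccccc5)c3)[C@@H](O)[C@@H]2c4c(O)c(CC#Cc6cc(OCc5ccccc5)c(OCc5ccccc5)c(OCc5ccccc5)c6)c(OCc5ccccc5)cc4OCc5ccccc5 | intermediate
14 | (2R,3S,4S)-7-benzyloxy-4-{4,6-dibenzyloxy-2-hydroxy-3-[(2Z)-3-(3,4,5-tribenzyloxyphenyl)prop-2-en-1-yl]phenyl}-2-(3,4,5-tribenzyloxyphenyl)chroman-3-ol | c5ccccc5COc1ccc2c(c1)O[C@H](c3cc(OCc5ccccc5)c(OCc5ccccc5)c(OCc5ccccc5)c3)[C@@H](O)[C@@H]2c4c(O)c(C/C=C\c6cc(OCc5ccccc5)c(OCc5ccccc5)c(OCc5ccccc5)c6)c(OCc5ccccc5)cc4OCc5ccccc5 | intermediate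
15 | bis(triethylsilyl) ether of 14 (chroman 3-O and phenol O silylated) | c5ccccc5COc1ccc2c(c1)O[C@H](c3cc(OCc5ccccc5)c(OCc5ccccc5)c(OCc5ccccc5)c3)[C@@H](O[Si](CC)(CC)CC)[C@@H]2c4c(O[Si](CC)(CC)CC)c(C/C=C\c6cc(OCc5ccccc5)c(OCc5ccccc5)c(OCc5ccccc5)c6)c(OCc5ccccc5)cc4OCc5ccccc5 | intermediate
16 | bis(triethylsilyl) ether of 17, side chain [(2R,3S)-3-(3,4,5-tribenzyloxyphenyl)oxiran-2-yl]methyl | c5ccccc5COc1ccc2c(c1)O[C@H](c3cc(OCc5ccccc5)c(OCc5ccccc5)c(OCc5ccccc5)c3)[C@@H](O[Si](CC)(CC)CC)[C@@H]2c4c(O[Si](CC)(CC)CC)c(C[C@H]8O[C@H]8c6cc(OCc5ccccc5)c(OCc5ccccc5)c(OCc5ccccc5)c6)c(OCc5ccccc5)cc4OCc5ccccc5 | intermediate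
17 | (2R,3S,4S)-7-benzyloxy-4-{4,6-dibenzyloxy-2-hydroxy-3-{[(2R,3S)-3-(3,4,5-tribenzyloxyphenyl)oxiran-2-yl]methyl}phenyl}-2-(3,4,5-tribenzyloxyphenyl)chroman-3-ol | c5ccccc5COc1ccc2c(c1)O[C@H](c3cc(OCc5ccccc5)c(OCc5ccccc5)c(OCc5ccccc5)c3)[C@@H](O)[C@@H]2c4c(O)c(C[C@H]8O[C@H]8c6cc(OCc5ccccc5)c(OCc5ccccc5)c(OCc5ccccc5)c6)c(OCc5ccccc5)cc4OCc5ccccc5 | intermediate
18 | nona-O-benzyl robinetinidol-(4α→8)-epigallocatechin, (2R,3R)-5,7-dibenzyloxy-8-[(2R,3S,4S)-7-benzyloxy-3-hydroxy-2-(3,4,5-tribenzyloxyphenyl)chroman-4-yl]-2-(3,4,5-tribenzyloxyphenyl)chroman-3-ol | c5ccccc5COc1ccc2c(c1)O[C@H](c3cc(OCc5ccccc5)c(OCc5ccccc5)c(OCc5ccccc5)c3)[C@@H](O)[C@@H]2c4c(OCc5ccccc5)cc(OCc5ccccc5)c6c4O[C@H](c7cc(OCc5ccccc5)c(OCc5ccccc5)c(OCc5ccccc5)c7)[C@H](O)C6 | intermediate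
19 | robinetinidol-(4α→8)-epigallocatechin (CNP0275321.3), (2R,3R)-8-[(2R,3S,4S)-3,7-dihydroxy-2-(3,4,5-trihydroxyphenyl)chroman-4-yl]-2-(3,4,5-trihydroxyphenyl)chromane-3,5,7-triol | Oc1ccc2c(c1)O[C@H](c1cc(O)c(O)c(O)c1)[C@@H](O)[C@@H]2c1c(O)cc(O)c2c1O[C@H](c1cc(O)c(O)c(O)c1)[C@H](O)C2 | target

**Step count and risks**

Total steps: 14. Longest linear sequence: 12 (steps 3–7, then 8–14).

Steps most likely to fail:

Step 13. The para-benzyloxy group on the lower ring B stabilises a benzylic cation, so the protonated oxirane may ionise before the C8a oxygen has bonded; rotation about C2–C3 would then erode the inversion at C2, and attack at C3 (5-exo) would give a dihydrobenzofuran. The fallback leaves the epoxide out and closes ring C by a Mitsunobu displacement. It sets out from 15. OsO4/NMO syn-dihydroxylation should give the (1S,2R) bis-silylated diol F1 as one of two diol diastereomers, separable because the upper unit is enantiopure. K2CO3 in MeOH removes only the aryl silyl ether to give the phenol diol F2. PPh3/DIAD in THF closes O1–C2 by SN2 inversion at the benzylic carbinol (syn addition plus inversion again gives 2,3-cis) to give the 3-O-triethylsilyl ether of the cyclised product F3. HF·pyridine in THF removes the last silyl group, and the fallback comes back at 18.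

Step 11. Oxygen transfer from the oxo-manganese species is stepwise, and a benzylic radical next to the electron-rich aryl ring can rotate before the ring closes, which leaks to the trans-epoxide. The large groups on both alkene carbons may also blunt the facial discrimination by the catalyst. The fallback gives up catalyst control for a concerted achiral oxidant and separation. It sets out from 15: dimethyldioxirane in acetone/CH2Cl2 at −20 °C should give, stereospecifically cis, 16 together with its oxirane diastereomer F4. The two are diastereomers because of the enantiopure upper unit and are separated by chromatography on base-washed silica (or later, as the flavan-3-ols after steps 12 and 13). The fallback comes back at 16.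

Step 8. The C4 cation has no 5-substituent, so attack of the phenol syn to the 3-hydroxyl (3,4-cis) can compete. Attack through the ring carbon between the two benzyloxy groups (which would lead to the 4→6 series) and self-condensation of 3 are further possible leaks. The fallback uses anchimeric assistance and sets out from 3. Ac2O/pyridine/DMAP gives the 3,4-di-O-acetate F5. Catalytic TMSOTf in CH2Cl2 at −78 °C ionises the 4-acetate; the 3-acetoxy group bridges the β-face as a dioxolanylium ion and 12 enters from the α-face to give the 3-O-acetate of the coupled alkyne F6. K2CO3/MeOH at rt removes the acetate, and the fallback comes back at 13.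

**Further compounds**

F1 | step 13 | bis(triethylsilyl) ether 15 in which the Z alkene is replaced by the (1S,2R)-1,2-diol, i.e. side chain (2R,3S)-2,3-dihydroxy-3-(3,4,5-tribenzyloxyphenyl)propyl | c5ccccc5COc1ccc2c(c1)O[C@H](c3cc(OCc5ccccc5)c(OCc5ccccc5)c(OCc5ccccc5)c3)[C@@H](O[Si](CC)(CC)CC)[C@@H]2c4c(O[Si](CC)(CC)CC)c(C[C@@H](O)[C@@H](O)c6cc(OCc5ccccc5)c(OCc5ccccc5)c(OCc5ccccc5)c6)c(OCc5ccccc5)cc4OCc5ccccc5
F2 | step 13 | F1 with the phenol oxygen free and the chroman 3-O-triethylsilyl ether kept | c5ccccc5COc1ccc2c(c1)O[C@H](c3cc(OCc5ccccc5)c(OCc5ccccc5)c(OCc5ccccc5)c3)[C@@H](O[Si](CC)(CC)CC)[C@@H]2c4c(O)c(C[C@@H](O)[C@@H](O)c6cc(OCc5ccccc5)c(OCc5ccccc5)c(OCc5ccccc5)c6)c(OCc5ccccc5)cc4OCc5ccccc5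
F3 | step 13 | 18 carrying a triethylsilyl ether on the upper-unit 3-oxygen | c5ccccc5COc1ccc2c(c1)O[C@H](c3cc(OCc5ccccc5)c(OCc5ccccc5)c(OCc5ccccc5)c3)[C@@H](O[Si](CC)(CC)CC)[C@@H]2c4c(OCc5ccccc5)cc(OCc5ccccc5)c6c4O[C@H](c7cc(OCc5ccccc5)c(OCc5ccccc5)c(OCc5ccccc5)c7)[C@H](O)C6
F4 | step 11 | diastereomer of 16 with the (2S,3R)-cis-oxirane | c5ccccc5COc1ccc2c(c1)O[C@H](c3cc(OCc5ccccc5)c(OCc5ccccc5)c(OCc5ccccc5)c3)[C@@H](O[Si](CC)(CC)CC)[C@@H]2c4c(O[Si](CC)(CC)CC)c(C[C@@H]8O[C@@H]8c6cc(OCc5ccccc5)c(OCc5ccccc5)c(OCc5ccccc5)c6)c(OCc5ccccc5)cc4OCc5ccccc5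
F5 | step 8 | 3,4-di-O-acetate of diol 3, ring configuration as in 3 | c5ccccc5COc1ccc2c(c1)O[C@H](c3cc(OCc5ccccc5)c(OCc5ccccc5)c(OCc5ccccc5)c3)[C@@H](OC(C)=O)[C@@H]2OC(C)=O
F6 | step 8 | 3-O-acetate of 13 | c5ccccc5COc1ccc2c(c1)O[C@H](c3cc(OCc5ccccc5)c(OCc5ccccc5)c(OCc5ccccc5)c3)[C@@H](OC(C)=O)[C@@H]2c4c(O)c(CC#Cc6cc(OCc5ccccc5)c(OCc5ccccc5)c(OCc5ccccc5)c6)c(OCc5ccccc5)cc4OCc5ccccc5
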